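**Retrosynthetic overview**
- Militarinone A is unveiled last by double O‑demethylation of a 2,4‑dimethoxypyridine N‑oxide that already carries the trienoyl chain and the cis‑diol.
- C2'=C3' comes from an aldol condensation of a 3‑acetylpyridine N‑oxide core with a C13 (2E,4E)‑dienal.
- The core is built on 5‑bromo‑2,4‑dimethoxypyridine: a light‑driven nickel/hydrogen‑atom‑transfer heteroarylation of a carbinol C–H of cyclohexane‑1,4‑diol forms C5–C1'' and sets the cis‑diol, then C3 acetylation and N‑oxidation follow before any alkene is present.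
- The dienal comes from two Wittig homologations of (2R,4R)‑2,4‑dimethylhexanal; its two methyl centres come from D‑lactate triflate (SN2, inversion) and (S)‑3‑bromo‑2‑methylpropan‑1‑ol.
- Ring order: no ring is made; the pyridine and cyclohexane rings are bought intact, and the pyridone appears only in the last step.

Assumption: the cyclohexane descriptors are read as the cis‑1,4‑diol (both hydroxyls on one face, pyridone trans to the secondary hydroxyl), and ethyl (R)‑2‑(triflyloxy)propanoate is taken as a catalogue item (otherwise one step from ethyl D‑lactate).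

**Route**

Step 1
Reactants: 1 (S)-3-bromo-2-methylpropan-1-ol
Product: 2 (R)-2-methylbutan-1-ol
Conditions: MeMgBr (3.0 equiv), Li2CuCl4 (3 mol %), THF, −20 → 23 °C; H2O
Reagents that add atoms: methylmagnesium bromide, C[Mg]Br
Why: Kochi-type copper-catalysed sp3–sp3 Grignard coupling replaces the primary bromide of the bromomagnesium alkoxide by methyl without touching the stereocentre bought in 1 (the descriptor changes S→R only through CIP priority).

Step 2
Reactants: 2 (R)-2-methylbutan-1-ol
Product: 3 (R)-1-bromo-2-methylbutane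
Conditions: PPh3, NBS, CH2Cl2, 0 → 23 °C; distil
Reagents that add atoms: N-bromosuccinimide, O=C1CCC(=O)N1Br
Why: Appel-type bromination proceeds by SN2 at the primary CH2, so the adjacent stereocentre is untouched.

Step 3
Reactants: 3 (R)-1-bromo-2-methylbutane; 4 ethyl (R)-2-{[(trifluoromethyl)sulfonyl]oxy}propanoate
Product: 6 ethyl (2R,4R)-2,4-dimethylhexanoate, via Grignard reagent 5 (not isolated)
Conditions: Mg, THF, 40 °C; then added to 4 (1.2 equiv), ZnCl2 (10 mol %), THF, 0 °C, 3 h
Reagents that add atoms: magnesium, [Mg] (retained only in intermediate 5)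
Why: Zinc-catalysed stereospecific SN2 alkylation of the lactate-derived α-triflyloxy ester by the in situ triorganozincate goes with clean inversion, so the bought (R)-lactate centre becomes the (2R) methyl centre while C4 is carried from 1.

Step 4
Reactants: 6 ethyl (2R,4R)-2,4-dimethylhexanoate
Product: 7 (2R,4R)-2,4-dimethylhexanal
Conditions: i-Bu2AlH (1.05 equiv), CH2Cl2, −78 °C; aq. KNaC4H4O6; used crude
Reagents that add atoms: none
Why: Partial ester reduction stops at the tetrahedral aluminium hemiacetal at −78 °C, giving the aldehyde without over-reduction or α-epimerisation.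

Step 5
Reactants: 7 (2R,4R)-2,4-dimethylhexanal; 8 2-(triphenyl-λ5-phosphanylidene)propanal
Product: 9 (2E,4R,6R)-2,4,6-trimethyloct-2-enal
Conditions: toluene, 90 °C, 16 h
Reagents that add atoms: none
Why: Wittig olefination with a stabilised α-methyl ylide gives the E-trisubstituted enal under neutral conditions that leave the α-stereocentre intact.

Step 6
Reactants: 9 (2E,4R,6R)-2,4,6-trimethyloct-2-enal; 10 2-(triphenyl-λ5-phosphanylidene)acetaldehyde
Product: 11 (2E,4E,6R,8R)-4,6,8-trimethyldeca-2,4-dienal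
Conditions: toluene, 80 °C, 24 h
Reagents that add atoms: none
Why: Wittig two-carbon homologation with the stabilised formylmethylene ylide forms the E-disubstituted alkene and delivers the dienal directly.

Step 7
Reactants: 12 5-bromo-2,4-dimethoxypyridine; 13 cyclohexane-1,4-diol (cis/trans mixture, 5 equiv)
Product: 14 cis-1-(4,6-dimethoxypyridin-3-yl)cyclohexane-1,4-diol
Conditions: [Ir(dF(CF3)ppy)2(dtbbpy)]PF6 (1 mol %), Ni(TMHD)2 (10 mol %), quinuclidine (30 mol %), ZnCl2 (1.5 equiv), K2HPO4 (2 equiv), DMSO, 450 nm LEDs, 25 °C, 24 h (dF(CF3)ppy = 2-(2,4-difluorophenyl)-5-(trifluoromethyl)pyridinato; dtbbpy = 4,4'-di-tert-butyl-2,2'-bipyridine; TMHD = 2,2,6,6-tetramethylheptane-3,5-dionato)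
Reagents that add atoms: none
Why: Proposed new method: the photoexcited trivalent iridium complex oxidises quinuclidine to its radical cation, which abstracts the hydridic carbinol C–H of the zinc alkoxide of either diol isomer to give one common tertiary α-oxy radical, and this is captured on its less hindered equatorial face by the aryl–nickel species formed from 12 and zerovalent nickel (a diketonate nickel source is chosen because it accepts tertiary radicals), so that reductive elimination from trivalent nickel forges C5–C1'' with the pyridyl equatorial and trans to the equatorial C4 oxygen (cis-diol, stereoconvergent, no chiral agent; minor trans-diol removed by crystallisation), the closest known reaction type being the photoredox/hydrogen-atom-transfer/nickel α-arylation of primary alcohols, here extended to a secondary carbinol C–H that ends as a fully substituted, diastereodefined carbinol.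

Step 8
Reactants: 14 cis-1-(4,6-dimethoxypyridin-3-yl)cyclohexane-1,4-diol
Product: 16 1-[5-(cis-1,4-dihydroxycyclohexyl)-2,4-dimethoxypyridin-3-yl]ethan-1-one, via trilithiated pyridine 15 (not isolated)
Conditions: n-BuLi (3.3 equiv), THF, −78 → −20 °C; MeC(O)N(OMe)Me (1.5 equiv), −78 → 0 °C; H2O
Reagents that add atoms: n-butyllithium, CCCC[Li] (lithium retained only in intermediate 15); N-methoxy-N-methylacetamide, CC(=O)N(C)OC
Why: Directed ortho-metalation occurs at the only C–H flanked by both methoxy groups (the two alkoxides are spectators), and Weinreb amide acylation stops at the ketone through its chelated tetrahedral adduct.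

Step 9
Reactants: 16 1-[5-(cis-1,4-dihydroxycyclohexyl)-2,4-dimethoxypyridin-3-yl]ethan-1-one
Product: 17 3-acetyl-5-(cis-1,4-dihydroxycyclohexyl)-2,4-dimethoxypyridine 1-oxide
Conditions: mCPBA (1.3 equiv), CH2Cl2, 0 → 23 °C, 12 h
Reagents that add atoms: 3-chloroperoxybenzoic acid, OOC(=O)c1cccc(Cl)c1
Why: Electrophilic N-oxidation of the pyridine nitrogen by the peracid is done before any alkene is present, and the alcohols and the hindered, twisted ketone are inert at this temperature.

Step 10
Reactants: 17 3-acetyl-5-(cis-1,4-dihydroxycyclohexyl)-2,4-dimethoxypyridine 1-oxide; 11 (2E,4E,6R,8R)-4,6,8-trimethyldeca-2,4-dienal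
Product: 19 5-(cis-1,4-dihydroxycyclohexyl)-2,4-dimethoxy-3-[(2E,4E,6E,8R,10R)-6,8,10-trimethyldodeca-2,4,6-trienoyl]pyridine 1-oxide, via aldol adduct 18 (not isolated)
Conditions: LiN(SiMe3)2 (3.1 equiv), THF, −78 °C, 30 min; 11 (1.1 equiv), −78 °C, 1 h; then MeOH (20 equiv), −78 → 23 °C, 4 h; H2O
Reagents that add atoms: none
Why: Directed Claisen–Schmidt aldol condensation, in which the preformed lithium enolate adds 1,2 to the dienal at −78 °C (too cold for ε-deprotonation at the C8' centre) and the aldolate then eliminates by E1cB on warming with methanol to the E-enone.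

Step 11
Reactants: 19 5-(cis-1,4-dihydroxycyclohexyl)-2,4-dimethoxy-3-[(2E,4E,6E,8R,10R)-6,8,10-trimethyldodeca-2,4,6-trienoyl]pyridine 1-oxide
Product: 20 militarinone A
Conditions: LiCl (20 equiv), DMF, 85 °C, N2 sweep, dark; then cold 0.1 M HCl to pH 4
Reagents that add atoms: none
Why: Krapcho-type nucleophilic O-demethylation, in which chloride attacks both methyl groups by SN2 because each oxygen is a good leaving group (N-oxide-activated 2-alkoxy, vinylogous-ester 4-alkoxy), unveiling the 1-hydroxy-2-pyridone without acid so the tertiary carbinol and the triene survive.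

**Compound list**
1 | (S)-3-bromo-2-methylpropan-1-ol | BrC[C@@H](C)CO | starting material
2 | (R)-2-methylbutan-1-ol | CC[C@@H](C)CO | intermediate
3 | (R)-1-bromo-2-methylbutane | CC[C@@H](C)CBr | intermediate
4 | ethyl (R)-2-{[(trifluoromethyl)sulfonyl]oxy}propanoate | C[C@@H](OS(=O)(=O)C(F)(F)F)C(=O)OCC | starting material
5 | (R)-2-methylbutylmagnesium bromide | CC[C@@H](C)C[Mg]Br | intermediate
6 | ethyl (2R,4R)-2,4-dimethylhexanoate | CC[C@@H](C)C[C@@H](C)C(=O)OCC | intermediate
7 | (2R,4R)-2,4-dimethylhexanal | CC[C@@H](C)C[C@@H](C)C=O | intermediate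
8 | 2-(triphenyl-λ5-phosphanylidene)propanal | CC(C=O)=P(c1ccccc1)(c1ccccc1)c1ccccc1 | starting material
9 | (2E,4R,6R)-2,4,6-trimethyloct-2-enal | CC[C@@H](C)C[C@@H](C)/C=C(C)/C=O | intermediate
10 | 2-(triphenyl-λ5-phosphanylidene)acetaldehyde | O=CC=P(c1ccccc1)(c1ccccc1)c1ccccc1 | starting material
11 | (2E,4E,6R,8R)-4,6,8-trimethyldeca-2,4-dienal | CC[C@@H](C)C[C@@H](C)/C=C(C)/C=C/C=O | intermediate
12 | 5-bromo-2,4-dimethoxypyridine | COc1cc(OC)c(Br)cn1 | starting material
13 | cyclohexane-1,4-diol (cis/trans mixture) | OC1CCC(O)CC1 | starting material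
14 | cis-1-(4,6-dimethoxypyridin-3-yl)cyclohexane-1,4-diol (hydroxyls cis, pyridyl trans to the C4 hydroxyl) | COc1cc(OC)c([C@]2(O)CC[C@@H](O)CC2)cn1 | intermediate
15 | dilithium cis-1-(5-lithio-4,6-dimethoxypyridin-3-yl)cyclohexane-1,4-bis(olate) | COc1ncc([C@]2(O[Li])CC[C@@H](O[Li])CC2)c(OC)c1[Li] | intermediate
16 | 1-[5-(cis-1,4-dihydroxycyclohexyl)-2,4-dimethoxypyridin-3-yl]ethan-1-one | CC(=O)c1c(OC)ncc([C@]2(O)CC[C@@H](O)CC2)c1OC | intermediate
17 | 3-acetyl-5-(cis-1,4-dihydroxycyclohexyl)-2,4-dimethoxypyridine 1-oxide | CC(=O)c1c(OC)[n+]([O-])cc([C@]2(O)CC[C@@H](O)CC2)c1OC | intermediate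
18 | 5-(cis-1,4-dihydroxycyclohexyl)-3-[(4E,6E,8R,10R)-3-hydroxy-6,8,10-trimethyldodeca-4,6-dienoyl]-2,4-dimethoxypyridine 1-oxide (both C3' epimers) | CC[C@@H](C)C[C@@H](C)/C=C(C)/C=C/C(O)CC(=O)c1c(OC)[n+]([O-])cc([C@]2(O)CC[C@@H](O)CC2)c1OC | intermediate
19 | 5-(cis-1,4-dihydroxycyclohexyl)-2,4-dimethoxy-3-[(2E,4E,6E,8R,10R)-6,8,10-trimethyldodeca-2,4,6-trienoyl]pyridine 1-oxide | CC[C@@H](C)C[C@@H](C)/C=C(C)/C=C/C=C/C(=O)c1c(OC)[n+]([O-])cc([C@]2(O)CC[C@@H](O)CC2)c1OC | intermediate
20 | militarinone A, 1,4-dihydroxy-5-(cis-1,4-dihydroxycyclohexyl)-3-[(2E,4E,6E,8R,10R)-6,8,10-trimethyldodeca-2,4,6-trienoyl]pyridin-2(1H)-one | CC[C@@H](C)C[C@@H](C)/C=C(C)/C=C/C=C/C(=O)c1c(O)c([C@]2(O)CC[C@@H](O)CC2)cn(O)c1=O | target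

**Totals**
Total step count: 11. Longest linear sequence: 8 steps (steps 1–6, 10, 11); the pyridine branch (steps 7–9) joins at step 10.

**Three steps most likely to fail**

Step 7 (the proposed light-driven heteroarylation) is the least certain step. Capture of a tertiary α-oxy radical by nickel may be slow, aryl ether formation or over-oxidation to the ketone may compete, and the cis:trans ratio is a prediction. The fallback uses known chemistry and sets out from 12. Bromine–lithium exchange (n-BuLi, THF, −78 °C) and addition to commercial 1,4-dioxaspiro[4.5]decan-8-one gives 8-(4,6-dimethoxypyridin-3-yl)-1,4-dioxaspiro[4.5]decan-8-ol F1. Mild ketal hydrolysis (PPTS, acetone/H2O, 50 °C) gives 4-(4,6-dimethoxypyridin-3-yl)-4-hydroxycyclohexan-1-one F2. NaBH4 (MeOH, −40 °C) then delivers hydride axially to the chair with equatorial pyridyl, giving the equatorial alcohol, which is cis-diol 14, where the route is rejoined.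

Step 10 (aldol condensation) may suffer from retro-aldol, sluggish E1cB dehydration, or base-induced loss of the C8' configuration through the extended enolate. The fallback replaces the aldol by a neutral Wittig olefination and sets out from 17. α-Bromination (CuBr2, EtOAc/CHCl3, 65 °C) gives 3-(2-bromoacetyl)-5-(cis-1,4-dihydroxycyclohexyl)-2,4-dimethoxypyridine 1-oxide F3. PPh3 (MeCN, 23 °C) gives {2-[5-(cis-1,4-dihydroxycyclohexyl)-2,4-dimethoxy-1-oxidopyridin-1-ium-3-yl]-2-oxoethyl}triphenylphosphonium bromide F4. Aqueous Na2CO3 gives the stabilised ylide 1-[5-(cis-1,4-dihydroxycyclohexyl)-2,4-dimethoxy-1-oxidopyridin-1-ium-3-yl]-2-(triphenyl-λ5-phosphanylidene)ethan-1-one F5, and heating this with 11 (toluene, 80 °C) gives 19, where the route is rejoined.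

Step 11 (final double demethylation) may stall after the first methyl group, divert by O-to-O methyl transfer to an N-methoxy pyridone, or isomerise the triene on prolonged heating. The fallback removes the methyl groups before the polyene exists and sets out from 17. NaSEt (DMF, 100 °C) gives 3-acetyl-1,4-dihydroxy-5-(cis-1,4-dihydroxycyclohexyl)pyridin-2(1H)-one F6. Its polyanion (LiN(i-Pr)2, 5.2 equiv, THF/DMPU, −78 °C) adds to 11 to give 1,4-dihydroxy-5-(cis-1,4-dihydroxycyclohexyl)-3-[(4E,6E,8R,10R)-3-hydroxy-6,8,10-trimethyldodeca-4,6-dienoyl]pyridin-2(1H)-one F7, which loses water on warming with MeOH and so arrives directly at 20.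

**Further compounds**
F1 | step 7 | 8-(4,6-dimethoxypyridin-3-yl)-1,4-dioxaspiro[4.5]decan-8-ol | COc1cc(OC)c(C2(O)CCC3(CC2)OCCO3)cn1
F2 | step 7 | 4-(4,6-dimethoxypyridin-3-yl)-4-hydroxycyclohexan-1-one | COc1cc(OC)c(C2(O)CCC(=O)CC2)cn1
F3 | step 10 | 3-(2-bromoacetyl)-5-(cis-1,4-dihydroxycyclohexyl)-2,4-dimethoxypyridine 1-oxide | BrCC(=O)c1c(OC)[n+]([O-])cc([C@]2(O)CC[C@@H](O)CC2)c1OC
F4 | step 10 | {2-[5-(cis-1,4-dihydroxycyclohexyl)-2,4-dimethoxy-1-oxidopyridin-1-ium-3-yl]-2-oxoethyl}triphenylphosphonium bromide | [Br-].O=C(C[P+](c1ccccc1)(c1ccccc1)c1ccccc1)c1c(OC)[n+]([O-])cc([C@]2(O)CC[C@@H](O)CC2)c1OC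
F5 | step 10 | 1-[5-(cis-1,4-dihydroxycyclohexyl)-2,4-dimethoxy-1-oxidopyridin-1-ium-3-yl]-2-(triphenyl-λ5-phosphanylidene)ethan-1-one | O=C(C=P(c1ccccc1)(c1ccccc1)c1ccccc1)c1c(OC)[n+]([O-])cc([C@]2(O)CC[C@@H](O)CC2)c1OC
F6 | step 11 | 3-acetyl-1,4-dihydroxy-5-(cis-1,4-dihydroxycyclohexyl)pyridin-2(1H)-one | CC(=O)c1c(O)c([C@]2(O)CC[C@@H](O)CC2)cn(O)c1=O
F7 | step 11 | 1,4-dihydroxy-5-(cis-1,4-dihydroxycyclohexyl)-3-[(4E,6E,8R,10R)-3-hydroxy-6,8,10-trimethyldodeca-4,6-dienoyl]pyridin-2(1H)-one | CC[C@@H](C)C[C@@H](C)/C=C(C)/C=C/C(O)CC(=O)c1c(O)c([C@]2(O)CC[C@@H](O)CC2)cn(O)c1=O
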